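**Retrosynthetic overview**
1. The target is a flavonol with 5-OH and 7,8-di-OMe on ring A and a 3,5-dihydroxy-4-methoxyphenyl ring B; the last step is hydrogenolysis of four benzyl ethers (O3, O5, O3′, O5′).
2. Ring C is the only ring made. It is closed late by O1–C2 cyclodehydration of a 2-benzyloxy-1,3-diketone, which comes from a Baker–Venkataraman shift (C3–C2 bond) of the ring B aroyl group off the C8a oxygen.
3. The strategy rests on this feature: in ring A the C5 hydroxyl and the C4 acyl carbon (on C4a) sit on adjacent carbons, next to the O1-bearing C8a. C5–O and C4a–C4 are cut together, back to an aryne across C4a/C5 that enters the C–O bond of 2-(benzyloxy)acetic acid.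
4. The C8a oxygen is carried as a MOM ether: it directs the aryne addition and, once O5 is benzylated and the MOM group removed, it becomes O1.
5. The aryne precursor, an ortho-silylaryl triflate, comes from 3-hydroxy-4,5-dimethoxybenzaldehyde (bromination, MOM ether, Dakin oxidation, retro-Brook shift and triflation). Ring B comes from methyl 3,5-dihydroxy-4-methoxybenzoate as its bis-benzyl acid chloride.

Key step: step 5

Assumption: bromination of 1 is taken to enter C2, between the hydroxyl and the formyl group, as it does in isovanillin. Flavone numbering (O1, C2 … C8a; rings A, B, C) is used for the ring A intermediates.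

**Step 1**
Reactants: 1 3-hydroxy-4,5-dimethoxybenzaldehyde
Product: 2 2-bromo-3-hydroxy-4,5-dimethoxybenzaldehyde
Conditions: Br2, NaOAc, AcOH, rt
Reagents that add atoms: bromine, BrBr
Why: Electrophilic aromatic bromination: the free hydroxyl is the strongest donor and C2 is both ortho to it and para to the C5 methoxy, so bromine should enter between OH and CHO as in isovanillin, with NaOAc taking up HBr.

**Step 2**
Reactants: 2 2-bromo-3-hydroxy-4,5-dimethoxybenzaldehyde
Product: 3 2-bromo-4,5-dimethoxy-3-(methoxymethoxy)benzaldehyde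
Conditions: MOMCl, iPr2NEt, CH2Cl2, 0 °C → rt
Reagents that add atoms: chloromethyl methyl ether, COCCl
Why: O-Alkylation of the phenol with chloromethyl methyl ether and an amine base (Williamson-type acetal formation) should be clean, since the ortho bromine raises the acidity of the phenol and neither the aldehyde nor the aryl bromide reacts.

**Step 3**
Reactants: 3 2-bromo-4,5-dimethoxy-3-(methoxymethoxy)benzaldehyde
Product: 5 2-bromo-4,5-dimethoxy-3-(methoxymethoxy)phenol, via aryl formate 4 (not isolated)
Conditions: mCPBA, CH2Cl2, rt; then K2CO3 (cat.), MeOH, rt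
Reagents that add atoms: 3-chloroperbenzoic acid (mCPBA), O=C(OO)c1cccc(Cl)c1
Why: Dakin-type Baeyer–Villiger oxidation: in the peracid adduct the electron-rich aryl group (para methoxy) migrates in preference to hydride to give formate 4, which mild methanolysis cleaves to the phenol without touching the MOM acetal or the bromide.

**Step 4**
Reactants: 5 2-bromo-4,5-dimethoxy-3-(methoxymethoxy)phenol
Product: 8 4,5-dimethoxy-3-(methoxymethoxy)-2-(trimethylsilyl)phenyl trifluoromethanesulfonate, via aryl silyl ether 6 (not isolated), via lithium 2-silylphenolate 7 (not isolated)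
Conditions: HMDS, THF, 70 °C, then evaporate; n-BuLi, THF, −78 °C; Tf2O, −78 °C → 0 °C
Reagents that add atoms: hexamethyldisilazane, C[Si](C)(C)N[Si](C)(C)C; trifluoromethanesulfonic anhydride, O=S(=O)(OS(=O)(=O)C(F)(F)F)C(F)(F)F
Why: After silylation of the phenol, bromine–lithium exchange at −78 °C (faster than any MOM-directed deprotonation) sets off the 1,3 O-to-C silyl shift (retro-Brook rearrangement) to phenolate 7, and Tf2O traps it as the ortho-silylaryl triflate, the standard way to fluoride-triggered aryne precursors.

**Step 5**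
Reactants: 8 4,5-dimethoxy-3-(methoxymethoxy)-2-(trimethylsilyl)phenyl trifluoromethanesulfonate; 9 2-(benzyloxy)acetic acid
Product: 11 2-(benzyloxy)-1-[6-hydroxy-3,4-dimethoxy-2-(methoxymethoxy)phenyl]ethan-1-one, via aryne 10 (not isolated)
Conditions: CsF (4 equiv), THF, 125 °C, sealed tube
Reagents that add atoms: none
Why: Fluoride attacks silicon of 8 and triflate leaves, giving aryne 10 with its triple bond across C4a and C5; the carboxylate of 9 adds through oxygen to C5, and the aryl anion left at C4a attacks the carbonyl of the aryl ester just formed, the strained four-membered alkoxide opening at once to the ortho-acyl phenoxide, so that C5–O and C4a–C4 arise in one operation. This is the known fluoride-induced insertion of arynes into the C–O bond of carboxylic acids, which gives ortho-hydroxyaryl ketones. No ring is closed in the product and no stereocentre is formed. The step needs regioselective addition to the unsymmetrical aryne: the MOM-oxy group on C8a, next to the triple bond, withdraws inductively and distorts the aryne so that C5 is the electrophilic terminus and the negative charge builds up at C4a beside oxygen, and C5 is also the less hindered end, flanked only by C6–H. Chelation of the cesium phenoxide by the new ketone should hold back a second arylation, and the MOM, methyl and benzyl ethers are inert to CsF.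

**Step 6**
Reactants: 11 2-(benzyloxy)-1-[6-hydroxy-3,4-dimethoxy-2-(methoxymethoxy)phenyl]ethan-1-one
Product: 12 2-(benzyloxy)-1-[6-(benzyloxy)-3,4-dimethoxy-2-(methoxymethoxy)phenyl]ethan-1-one
Conditions: BnBr, K2CO3, DMF, 50 °C
Reagents that add atoms: benzyl bromide, BrCc1ccccc1
Why: Williamson etherification of the hydrogen-bonded C5 phenol, which carbonate in DMF deprotonates far more readily than it enolises the ketone, puts a benzyl group on O5 that stays until the last step.

**Step 7**
Reactants: 12 2-(benzyloxy)-1-[6-(benzyloxy)-3,4-dimethoxy-2-(methoxymethoxy)phenyl]ethan-1-one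
Product: 13 2-(benzyloxy)-1-[6-(benzyloxy)-2-hydroxy-3,4-dimethoxyphenyl]ethan-1-one
Conditions: conc. HCl (cat.), MeOH, 50 °C
Reagents that add atoms: none
Why: Acid-catalysed transacetalisation to methanol removes the MOM group alone, because benzyl and methyl aryl ethers and the α-benzyloxy ketone are stable to dilute methanolic HCl, and this frees the C8a hydroxyl that will become O1.

**Step 8**
Reactants: 14 methyl 3,5-dihydroxy-4-methoxybenzoate
Product: 15 methyl 3,5-bis(benzyloxy)-4-methoxybenzoate
Conditions: BnBr, K2CO3, DMF, 60 °C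
Reagents that add atoms: benzyl bromide, BrCc1ccccc1
Why: Double Williamson etherification of the two equivalent phenols; the methyl ester is untouched by K2CO3 in DMF.

**Step 9**
Reactants: 15 methyl 3,5-bis(benzyloxy)-4-methoxybenzoate
Product: 16 3,5-bis(benzyloxy)-4-methoxybenzoic acid
Conditions: LiOH, THF/MeOH/H2O, 50 °C; then 1 M HCl
Reagents that add atoms: lithium hydroxide, [Li+].[OH-]
Why: Saponification of the methyl ester by hydroxide (acyl–oxygen cleavage) followed by acidification gives the acid, the benzyl ethers being inert to base.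

**Step 10**
Reactants: 16 3,5-bis(benzyloxy)-4-methoxybenzoic acid
Product: 17 3,5-bis(benzyloxy)-4-methoxybenzoyl chloride
Conditions: (COCl)2, DMF (cat.), CH2Cl2, 0 °C → rt
Reagents that add atoms: oxalyl chloride, O=C(Cl)C(=O)Cl
Why: Acid chloride formation with oxalyl chloride under DMF catalysis (Vilsmeier-type chloroiminium activation) proceeds under near-neutral conditions that leave the benzyl ethers intact.

**Step 11**
Reactants: 13 2-(benzyloxy)-1-[6-(benzyloxy)-2-hydroxy-3,4-dimethoxyphenyl]ethan-1-one; 17 3,5-bis(benzyloxy)-4-methoxybenzoyl chloride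
Product: 18 3-(benzyloxy)-2-[2-(benzyloxy)acetyl]-5,6-dimethoxyphenyl 3,5-bis(benzyloxy)-4-methoxybenzoate
Conditions: Et3N, DMAP (cat.), CH2Cl2, 0 °C → rt
Reagents that add atoms: none
Why: DMAP-catalysed O-acylation of the only free hydroxyl, the C8a phenol, gives the aryl ester needed for the acyl shift, the acid chloride being reactive enough for this flanked, hydrogen-bonded phenol.

**Step 12**
Reactants: 18 3-(benzyloxy)-2-[2-(benzyloxy)acetyl]-5,6-dimethoxyphenyl 3,5-bis(benzyloxy)-4-methoxybenzoate
Product: 19 2-(benzyloxy)-1-[6-(benzyloxy)-2-hydroxy-3,4-dimethoxyphenyl]-3-[3,5-bis(benzyloxy)-4-methoxyphenyl]propane-1,3-dione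
Conditions: LiN(SiMe3)2 (3 equiv), THF, −78 °C → rt; then 1 M HCl
Reagents that add atoms: none
Why: Baker–Venkataraman rearrangement: the lithium enolate of the α-benzyloxy ketone attacks the neighbouring aryl ester through a six-membered cyclic alkoxide and the aroyl group moves from O to C3, forming the C3–C2 bond and a stabilised phenolate–diketonate that drives the shift; the new stereocentre at C3 is formed without control (racemic, enolisable) and disappears in step 13.

**Step 13**
Reactants: 19 2-(benzyloxy)-1-[6-(benzyloxy)-2-hydroxy-3,4-dimethoxyphenyl]-3-[3,5-bis(benzyloxy)-4-methoxyphenyl]propane-1,3-dione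
Product: 20 3,5-bis(benzyloxy)-2-[3,5-bis(benzyloxy)-4-methoxyphenyl]-7,8-dimethoxy-4H-chromen-4-one
Conditions: p-TsOH·H2O (cat.), toluene, 90 °C
Reagents that add atoms: none
Why: Acid-catalysed cyclodehydration: the C8a hydroxyl adds to the ring B ketone (6-exo-trig hemiketal formation) and loss of water, driven by formation of the conjugated 4-pyranone, closes ring C through the O1–C2 bond, and since only this phenol is free no isomeric chromone can form.

**Step 14**
Reactants: 20 3,5-bis(benzyloxy)-2-[3,5-bis(benzyloxy)-4-methoxyphenyl]-7,8-dimethoxy-4H-chromen-4-one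
Product: 21 3,5-dihydroxy-2-(3,5-dihydroxy-4-methoxyphenyl)-7,8-dimethoxy-4H-chromen-4-one
Conditions: H2 (1 atm), 10% Pd/C, THF/MeOH, rt
Reagents that add atoms: none
Why: Catalytic hydrogenolysis cleaves the four benzyl ethers (O3, O5, O3′, O5′) under neutral conditions at room temperature, under which the tetrasubstituted vinylogous-ester C2=C3 bond, the ketone and the methyl ethers should persist and no acid-induced ring opening can scramble the 5-hydroxy-7,8-dimethoxy pattern.

**Compound list**
1 | 3-hydroxy-4,5-dimethoxybenzaldehyde | COc1cc(C=O)cc(O)c1OC | starting material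
2 | 2-bromo-3-hydroxy-4,5-dimethoxybenzaldehyde | O=Cc1cc(OC)c(OC)c(O)c1Br | intermediate
3 | 2-bromo-4,5-dimethoxy-3-(methoxymethoxy)benzaldehyde | O=Cc1cc(OC)c(OC)c(OCOC)c1Br | intermediate
4 | 2-bromo-4,5-dimethoxy-3-(methoxymethoxy)phenyl formate (not isolated) | O=COc1cc(OC)c(OC)c(OCOC)c1Br | intermediate
5 | 2-bromo-4,5-dimethoxy-3-(methoxymethoxy)phenol | Oc1cc(OC)c(OC)c(OCOC)c1Br | intermediate
6 | [2-bromo-4,5-dimethoxy-3-(methoxymethoxy)phenoxy]trimethylsilane (not isolated) | C[Si](C)(C)Oc1cc(OC)c(OC)c(OCOC)c1Br | intermediate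
7 | lithium 4,5-dimethoxy-3-(methoxymethoxy)-2-(trimethylsilyl)phenolate (not isolated) | [Li+].[O-]c1cc(OC)c(OC)c(OCOC)c1[Si](C)(C)C | intermediate
8 | 4,5-dimethoxy-3-(methoxymethoxy)-2-(trimethylsilyl)phenyl trifluoromethanesulfonate | COCOc1c(OC)c(OC)cc(OS(=O)(=O)C(F)(F)F)c1[Si](C)(C)C | intermediate
9 | 2-(benzyloxy)acetic acid | OC(=O)COCc1ccccc1 | starting material
10 | 4,5-dimethoxy-3-(methoxymethoxy)benzyne (1,2-didehydrobenzene, triple bond across C4a/C5; not isolated) | COCOC1=C(OC)C(OC)=CC#C1 | intermediate
11 | 2-(benzyloxy)-1-[6-hydroxy-3,4-dimethoxy-2-(methoxymethoxy)phenyl]ethan-1-one | COCOc1c(OC)c(OC)cc(O)c1C(=O)COCc1ccccc1 | intermediate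
12 | 2-(benzyloxy)-1-[6-(benzyloxy)-3,4-dimethoxy-2-(methoxymethoxy)phenyl]ethan-1-one | COCOc1c(OC)c(OC)cc(OCc2ccccc2)c1C(=O)COCc1ccccc1 | intermediate
13 | 2-(benzyloxy)-1-[6-(benzyloxy)-2-hydroxy-3,4-dimethoxyphenyl]ethan-1-one | COc1cc(OCc2ccccc2)c(C(=O)COCc2ccccc2)c(O)c1OC | intermediate
14 | methyl 3,5-dihydroxy-4-methoxybenzoate | COC(=O)c1cc(O)c(OC)c(O)c1 | starting material
15 | methyl 3,5-bis(benzyloxy)-4-methoxybenzoate | COC(=O)c1cc(OCc2ccccc2)c(OC)c(OCc2ccccc2)c1 | intermediate
16 | 3,5-bis(benzyloxy)-4-methoxybenzoic acid | OC(=O)c1cc(OCc2ccccc2)c(OC)c(OCc2ccccc2)c1 | intermediate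
17 | 3,5-bis(benzyloxy)-4-methoxybenzoyl chloride | O=C(Cl)c1cc(OCc2ccccc2)c(OC)c(OCc2ccccc2)c1 | intermediate
18 | 3-(benzyloxy)-2-[2-(benzyloxy)acetyl]-5,6-dimethoxyphenyl 3,5-bis(benzyloxy)-4-methoxybenzoate | COc1cc(OCc2ccccc2)c(C(=O)COCc2ccccc2)c(OC(=O)c2cc(OCc3ccccc3)c(OC)c(OCc3ccccc3)c2)c1OC | intermediate
19 | 2-(benzyloxy)-1-[6-(benzyloxy)-2-hydroxy-3,4-dimethoxyphenyl]-3-[3,5-bis(benzyloxy)-4-methoxyphenyl]propane-1,3-dione (racemic at C2 of the propane chain) | COc1cc(OCc2ccccc2)c(C(=O)C(OCc2ccccc2)C(=O)c2cc(OCc3ccccc3)c(OC)c(OCc3ccccc3)c2)c(O)c1OC | intermediate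
20 | 3,5-bis(benzyloxy)-2-[3,5-bis(benzyloxy)-4-methoxyphenyl]-7,8-dimethoxy-4H-chromen-4-one | COc1cc(OCc2ccccc2)c2c(=O)c(OCc3ccccc3)c(-c3cc(OCc4ccccc4)c(OC)c(OCc4ccccc4)c3)oc2c1OC | intermediate
21 | 3,5-dihydroxy-2-(3,5-dihydroxy-4-methoxyphenyl)-7,8-dimethoxy-4H-chromen-4-one | COc1cc(O)c2c(=O)c(O)c(-c3cc(O)c(OC)c(O)c3)oc2c1OC | target

**Step count**
Total: 14 steps. Longest linear sequence: 11 steps (steps 1–7 and 11–14, from 1). The ring B branch (steps 8–10) joins at step 11.

**Steps most likely to fail**

1. Step 5 (aryne insertion). The aryl anion may be protonated by free acid or bifluoride before it reaches the ester carbonyl, which stops the sequence at the O-aryl ester. The product phenoxide may also add to a second aryne, and some carboxylate may add at C4a. The fallback fixes the acyl position by the bromine atom instead of by aryne regiochemistry. It sets out from 5, which would be benzylated (BnBr, K2CO3, DMF) to 1-(benzyloxy)-2-bromo-4,5-dimethoxy-3-(methoxymethoxy)benzene F1. In parallel, 9 would be converted with oxalyl chloride (cat. DMF) into 2-(benzyloxy)acetyl chloride F2, and this with MeNHOMe·HCl and Et3N into 2-(benzyloxy)-N-methoxy-N-methylacetamide F3. Bromine–lithium exchange on F1 (n-BuLi, THF, −78 °C) would give [2-(benzyloxy)-4,5-dimethoxy-6-(methoxymethoxy)phenyl]lithium F4. Addition of F4 to F3 gives the chelated tetrahedral adduct lithium 2-(benzyloxy)-1-[6-(benzyloxy)-3,4-dimethoxy-2-(methoxymethoxy)phenyl]-1-[methoxy(methyl)amino]ethan-1-olate F5. An AcOH quench collapses F5 to ketone 12, where the route is rejoined at step 7.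

2. Step 1 (bromination). Bromine may enter para to the hydroxyl (C6) instead of between OH and CHO, or the ring may be brominated twice. The fallback places bromine by directed ortho-lithiation and sets out from 1. The phenol would first be protected (MOMCl, iPr2NEt, CH2Cl2) as 3,4-dimethoxy-5-(methoxymethoxy)benzaldehyde F6. Lithium N,N,N′-trimethylethylenediamide (THF, −20 °C) would add to the formyl group to give the lithium α-amino alkoxide, lithium [3,4-dimethoxy-5-(methoxymethoxy)phenyl]{[2-(dimethylamino)ethyl](methyl)amino}methanolate F7. This masks the aldehyde and, together with the MOM ether (a better ortho director than the methoxy group on the other side), should direct n-BuLi to the carbon between them, giving the ring-lithiated α-amino alkoxide F8. Trapping with 1,2-dibromo-1,1,2,2-tetrachloroethane at −78 °C gives the brominated α-amino alkoxide F9, and aqueous work-up releases the aldehyde. The route is rejoined at 3, before step 3.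

3. Step 12 (acyl shift). Acyl transfer to the crowded, twisted α-alkoxy enolate may be slow, and the base may instead cleave the aryl ester back to the phenol. The fallback replaces the intramolecular shift by direct C-acylation and sets out from 13 and 17, leaving out step 11. 13 would be converted with excess LiN(SiMe3)2 (THF, −78 °C) into its dilithium phenolate–enolate and 17 added. Acylation at the enolate carbon and an acidic quench would give 19, where the route is rejoined at step 13.

**Further compounds**
F1 | step 5 | 1-(benzyloxy)-2-bromo-4,5-dimethoxy-3-(methoxymethoxy)benzene | COCOc1c(Br)c(OCc2ccccc2)cc(OC)c1OC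
F2 | step 5 | 2-(benzyloxy)acetyl chloride | O=C(Cl)COCc1ccccc1
F3 | step 5 | 2-(benzyloxy)-N-methoxy-N-methylacetamide | CON(C)C(=O)COCc1ccccc1
F4 | step 5 | [2-(benzyloxy)-4,5-dimethoxy-6-(methoxymethoxy)phenyl]lithium | [Li]c1c(OCc2ccccc2)cc(OC)c(OC)c1OCOC
F5 | step 5 | lithium 2-(benzyloxy)-1-[6-(benzyloxy)-3,4-dimethoxy-2-(methoxymethoxy)phenyl]-1-[methoxy(methyl)amino]ethan-1-olate | COCOc1c(C(O[Li])(COCc2ccccc2)N(C)OC)c(OCc2ccccc2)cc(OC)c1OC
F6 | step 1 | 3,4-dimethoxy-5-(methoxymethoxy)benzaldehyde | COCOc1cc(C=O)cc(OC)c1OC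
F7 | step 1 | lithium [3,4-dimethoxy-5-(methoxymethoxy)phenyl]{[2-(dimethylamino)ethyl](methyl)amino}methanolate | COCOc1cc(C(O[Li])N(C)CCN(C)C)cc(OC)c1OC
F8 | step 1 | lithium [2-lithio-4,5-dimethoxy-3-(methoxymethoxy)phenyl]{[2-(dimethylamino)ethyl](methyl)amino}methanolate | COCOc1c([Li])c(C(O[Li])N(C)CCN(C)C)cc(OC)c1OC
F9 | step 1 | lithium [2-bromo-4,5-dimethoxy-3-(methoxymethoxy)phenyl]{[2-(dimethylamino)ethyl](methyl)amino}methanolate | COCOc1c(Br)c(C(O[Li])N(C)CCN(C)C)cc(OC)c1OC
F0 | step 12 | none | none
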